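## Analysis of the target

Isoanhydroicaritin (13) is a flavonol: a 4H-chromen-4-one in which the benzo ring A (C4a to C8a) is fused to the pyranone ring C (O1, C2, C3, C4), with ring B, a 4-hydroxyphenyl group, on C2. Ring A is fully differentiated, with a free hydroxyl at C5, a lone hydrogen at C6, a methyl ether at C7 and a 3-methylbut-2-enyl (prenyl) chain at C8; ring C carries the enolic C3 hydroxyl next to the C4 carbonyl. The molecule has no stereocentre, and the prenyl double bond bears two identical methyl groups, so no configuration has to be set or preserved. The sensitive parts are the trisubstituted prenyl alkene (attacked by electrophilic oxidants, and by protic nucleophiles under strong acid), the electron-rich phloroglucinol-type ring A, and the 3-hydroxy-4-pyranone unit, which is air-sensitive under strongly basic conditions. The difficulty is regiochemical and chemoselective: the prenyl group must end at C8 and not C6, the oxygens at C5, C7 and C4' must be told apart so that only C7 stays methylated, and the C3 oxygen must arrive without an oxidation that the prenyl group would not survive. The strategy rests on the sequence O1–C2–C3–C4 of ring C: O1 and C4 are the phenol oxygen and the formyl carbon of a ring A salicylaldehyde, and C2–C3 is an alkyne that already carries ring B on C2 and a silyl-protected oxygen on C3.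

## Retrosynthetic reasoning

**13 to 12 (O–CH2 bonds at O5 and O4').** The two phenols that are not involved in ring C are masked as methoxymethyl ethers. On ring A this is essential, because a free C5 hydroxyl would be a second site for the metal in the annulation and would lead to the 6-prenyl isomer. The acetal is chosen because it survives base, organolithium reagents, heat, fluoride and electrolysis, and leaves with dilute acid. No free hydroxyl flanks the prenyl group (C7 is a methyl ether, the other neighbour is O1), so acid cannot close a chroman ring.

**12 to 11 (O3–Si bond).** The C3 oxygen is carried as a triisopropylsilyl ether. The bulky silyl group is what makes the alkyne partner an isolable ynol ether. It is removed with a buffered fluoride source before the acid step, so that the acid only has to cleave two acetals.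

**11 to 5 and 10 (C4–C3 and O1–C2, the key disconnection).** Both bonds end on the two alkyne carbons, so cutting here splits ring C into two fragments of similar size. C4 is then an existing formyl carbon and O1 an existing phenol, and the coupling is a net loss of two hydrogens, which an anode can accept. C3 arrives already oxygenated. Cutting C2–C1' or C4a–C4 instead would require a halogenated ring or a separate one-carbon carbonyl source and would leave C3 unoxidised. The forward reaction has to metalate the formyl C–H from the rhodium-bound phenoxide, insert the alkyne with the acyl group on the oxygen-bearing carbon, and close the C–O bond.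

**5 to 4 (the C=C bond of the prenyl group).** The isopropylidene end is added by olefin cross-metathesis to an allyl group. An intact prenyl ether would rearrange with allylic inversion to the 1,1-dimethylallyl isomer, whereas an allyl group rearranges cleanly and can be extended afterwards.

**4 to 3 (the C8–CH2 bond).** An aromatic Claisen rearrangement delivers the carbon chain to the carbon ortho to the oxygen that becomes O1. The other ortho carbon carries the formyl group, so the C8 versus C6 question is settled by connectivity. The rearrangement also frees the one hydroxyl that step 7 needs, while the other ring A oxygen stays protected.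

**3 to 2 to 1 (two O–C bonds).** The two hydroxyls of 1 are equivalent, so the first etherification poses no regiochemical problem. It should stop at the mono-ether 2 because the remaining hydroxyl is hydrogen-bonded to the formyl oxygen. That hydroxyl is then O-allylated to give 3.

**10 to 9 to 8 to 7 to 6 (O–Si, then the alkyne carbons).** Siloxyalkyne 10 is the O-silylated form of ynolate 9. The ynolate comes from ester 7 by a Kowalski sequence via 8, in which the aryl group migrates from the ester carbon to an added one-carbon carbenoid. The ester carbon thus becomes the oxygen-bearing C3 and the added carbon becomes C2. Ester 7 is the acetal of the commercial phenol 6.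

## Alternatives that were turned down

Alternative 1: Ring A is disconnected at C5–C6 and C4a–C8a. The two pieces are the silyl ketene acetal diene {[1,3-dimethoxy-2-(3-methylbut-2-en-1-yl)buta-1,3-dien-1-yl]oxy}trimethylsilane A2 and the ketene acetal enone 4,4-dimethoxybut-3-en-2-one A3. Diene A2 carries C6, C7, C8 and C8a with the prenyl group on the future C8, and enone A3 carries C4a, C5 and the acetyl group. In the forward step TiCl4 at low temperature joins the terminal carbon of A2 to the acetal carbon of A3 with loss of one methoxy group. NaOMe in the same flask then closes C4a onto the ester carbon and aromatises to 1-[2-hydroxy-4,6-dimethoxy-3-(3-methylbut-2-en-1-yl)phenyl]ethan-1-one A1.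
- For: the prenyl position is fixed by a simple enolate C-alkylation before A2 is made, the formal (3+3) benzannulation is a known reaction type, and the materials are cheap. On known precedent it is stronger than the chosen route.
- Against: A1 has both ring A oxygens as methyl ethers, so a late selective C5 demethylation with a Lewis acid is needed next to the prenyl alkene. All of ring C is still missing: aldol condensation with a ring B aldehyde, then oxidative cyclisation. A 6'-alkoxychalcone tends to give the aurone under Algar–Flynn–Oyamada conditions. The C3 oxygen must still be introduced oxidatively.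
- Comparison: the chosen strategy is convergent, delivers C3 already oxygenated, and keeps the three phenolic oxygens differentiated from the start.

Alternative 2: Ring A is disconnected at C8a–C8 and C6–C7 into 3-ethoxycyclobut-2-en-1-one A5 and the ynol ether 1-methoxy-5-methylhex-4-en-1-yne A6. Cyclobutenone A5 supplies C8a, C6, C5 and C4a, and alkyne A6 supplies C8 and C7. In the forward Danheiser benzannulation, heating opens A5 to a vinylketene, A6 adds across the ketene, and ring opening followed by six-electron electrocyclisation gives 5-ethoxy-3-methoxy-2-(3-methylbut-2-en-1-yl)phenol A4.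
- For: the step is reagent-free and regiospecific, and it gives the prenyl group between the hydroxyl and the methoxy group with three distinguishable oxygens. On ring A regiocontrol it is as strong as the chosen route.
- Against: A4 has no carbon at C4a, so an ortho-selective formylation is needed that must beat the position para to the hydroxyl. The result would be a salicylaldehyde of the same type as 5, reached by a longer path and with an ethyl ether at C5 that is harder to remove than an acetal. A6 is a volatile, acid-sensitive skipped enyne that needs its own synthesis and may isomerise on heating. Ring C and the C3 oxygen remain to be built.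
- Comparison: the chosen route reaches 5 in four steps from an aldehyde that already has the formyl carbon.

Alternative 3: Ring C is disconnected at C4a–C4, C4–C3 and O1–C2 into three components: 2-iodo-5-methoxy-3-(methoxymethoxy)-6-(3-methylbut-2-en-1-yl)phenol A8, the terminal alkyne 1-ethynyl-4-(methoxymethoxy)benzene A9 and carbon monoxide A10. In the forward step PdCl2(PPh3)2 in Et2NH effects oxidative addition of A8, insertion of A10, alkynylation by A9 and amine-mediated 6-endo closure to 7-methoxy-5-(methoxymethoxy)-2-[4-(methoxymethoxy)phenyl]-8-(3-methylbut-2-en-1-yl)-4H-chromen-4-one A7.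
- For: three bonds form in one step, A9 is a simple terminal alkyne that needs no ynolate chemistry, and the reaction type is established for 2-iodophenols. On precedent it is clearly stronger than the chosen key step.
- Against: A7 lacks the C3 oxygen, so a late C3 metalation and oxidation is added in the presence of the prenyl group. A8 needs a regioselective iodination between the hydroxyl and the acetal on a ring with a second open position. A8 is a doubly ortho-substituted, electron-rich aryl iodide that should be slow in oxidative addition to zerovalent palladium. The gas A10 has to be handled under pressure.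
- Comparison: the chosen strategy uses the formyl carbon already on the ring, needs no halogenation, and saves the C3 oxidation. A7 is kept as the fallback intermediate should the key step fail.

Key step: step 7

Assumption: 2,6-dihydroxy-4-methoxybenzaldehyde (1) is treated as a purchasable building block.

## Route

Step 1
Reactants: 1 2,6-dihydroxy-4-methoxybenzaldehyde
Product: 2 2-hydroxy-4-methoxy-6-(methoxymethoxy)benzaldehyde
Conditions: MOMCl (1.05 equiv), i-Pr2NEt, CH2Cl2, 0 °C
Reagents that add atoms: chloromethyl methyl ether (MOMCl), COCCl
Why: Phenol O-alkylation to the methoxymethyl acetal; the two hydroxyls of 1 are equivalent, and after the first etherification the remaining one is held in a hydrogen bond to the formyl oxygen, which should stop the reaction at the mono-ether.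

Step 2
Reactants: 2 2-hydroxy-4-methoxy-6-(methoxymethoxy)benzaldehyde
Product: 3 4-methoxy-2-(methoxymethoxy)-6-(prop-2-en-1-yloxy)benzaldehyde
Conditions: allyl bromide, K2CO3, DMF, 50 °C
Reagents that add atoms: allyl bromide, C=CCBr
Why: Williamson ether synthesis; carbonate in a dipolar aprotic solvent breaks the chelate and the phenoxide is O-allylated, and the acetal and aldehyde are inert to these conditions.

Step 3
Reactants: 3 4-methoxy-2-(methoxymethoxy)-6-(prop-2-en-1-yloxy)benzaldehyde
Product: 4 2-hydroxy-4-methoxy-6-(methoxymethoxy)-3-(prop-2-en-1-yl)benzaldehyde
Conditions: PhNEt2, 190 °C, sealed tube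
Reagents that add atoms: none
Why: Aromatic Claisen rearrangement; the productive [3,3] shift ends on the one unsubstituted ortho carbon (the future C8), tautomerisation restores the phenol, and the basic amine solvent protects the acetal from adventitious acid.

Step 4
Reactants: 4 2-hydroxy-4-methoxy-6-(methoxymethoxy)-3-(prop-2-en-1-yl)benzaldehyde
Product: 5 2-hydroxy-4-methoxy-6-(methoxymethoxy)-3-(3-methylbut-2-en-1-yl)benzaldehyde
Conditions: second-generation Grubbs catalyst RuCl2(=CHPh)(PCy3)(H2IMes) (5 mol %), 2-methyl-2-butene/CH2Cl2, 40 °C, sealed vessel
Reagents that add atoms: 2-methyl-2-butene, CC=C(C)C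
Why: Olefin cross-metathesis of a terminal allylarene with a large excess of 2-methyl-2-butene, which exchanges the terminal methylene for an isopropylidene group; any 2-butenyl by-product re-enters the cycle, and phenols and aldehydes are tolerated by the ruthenium carbene.

Step 5
Reactants: 6 methyl 4-hydroxybenzoate
Product: 7 methyl 4-(methoxymethoxy)benzoate
Conditions: MOMCl, i-Pr2NEt, CH2Cl2, 0 °C to rt
Reagents that add atoms: chloromethyl methyl ether (MOMCl), COCCl
Why: Standard acetal protection of an acidic phenol; the ester is untouched.

Step 6
Reactants: 7 methyl 4-(methoxymethoxy)benzoate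
Product: 10 triisopropyl({[4-(methoxymethoxy)phenyl]ethynyl}oxy)silane, via lithium dibromoenolate 8 (not isolated), via lithium ynolate 9 (not isolated)
Conditions: CH2Br2, LiTMP, THF, −78 °C; LiN(SiMe3)2, −78 °C; n-BuLi, −78 °C to rt; TIPSCl (excess), −78 °C to rt
Reagents that add atoms: dibromomethane, BrCBr; chlorotriisopropylsilane (TIPSCl), CC(C)[Si](Cl)(C(C)C)C(C)C
Why: Kowalski ester homologation stopped at the ynolate: acylation of dibromomethyllithium by 7 and enolisation with LiN(SiMe3)2 give 8, bromine–lithium exchange triggers the carbenoid 1,2-shift of the aryl group to give 9, and the bulky silyl chloride silylates the ynolate on oxygen, not on carbon.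

Step 7
Reactants: 5 2-hydroxy-4-methoxy-6-(methoxymethoxy)-3-(3-methylbut-2-en-1-yl)benzaldehyde, 10 triisopropyl({[4-(methoxymethoxy)phenyl]ethynyl}oxy)silane
Product: 11 7-methoxy-5-(methoxymethoxy)-2-[4-(methoxymethoxy)phenyl]-8-(3-methylbut-2-en-1-yl)-3-[(triisopropylsilyl)oxy]-4H-chromen-4-one
Conditions: [Cp*RhCl2]2 (5 mol %), NaOPiv, n-Bu4NPF6, anhydrous MeCN, 60 °C; undivided cell, graphite felt anode, Pt cathode, constant current (about 2 mA); 10 (1.5 equiv) added slowly
Reagents that add atoms: none
Why: Proposed new method: pivalate-assisted exchange places the phenoxide of 5 on trivalent rhodium, and concerted metalation–deprotonation of the neighbouring formyl C–H gives a five-membered acyl rhodacycle; 10 then inserts into the rhodium–acyl bond to give a seven-membered oxarhodacycle, and C–O reductive elimination releases 11 and monovalent rhodium, which the anode returns to trivalent rhodium while the pivalic acid formed is reduced to H2 at the cathode. The closest known reaction type is the rhodium-catalysed oxidative annulation of salicylaldehydes with internal alkynes to chromones run with Cu(OAc)2, together with anodic turnover of Cp*Rh catalysts in C–H/O–H alkyne annulations; a siloxyalkyne has not been shown as the two-carbon partner. Ring C is closed as a six-membered pyranone by C(sp2)–O reductive elimination from the seven-membered rhodacycle, a formal (4+2) annulation of the O1–C8a–C4a–C4 unit with the alkyne. No stereocentre is formed. The step needs a single orientation of insertion: the ynol ether is polarised with its oxygen-bearing carbon electrophilic and its aryl-bearing carbon nucleophilic, so the acyl group should migrate to the former (C4–C3) while rhodium stays on the aryl-substituted carbon, the position it also prefers with aryl alkyl alkynes, and O1–C2 follows. Site selectivity on ring A is secured because the second oxygen is an acetal, so only the hydroxyl next to the prenyl group can bind rhodium. Chemoselectivity rests on the trisubstituted prenyl alkene being a poor insertion partner, on the low potential of the mediated oxidation, and on the anhydrous, pivalate-buffered aprotic medium that keeps the siloxyalkyne from protonation.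

Step 8
Reactants: 11 7-methoxy-5-(methoxymethoxy)-2-[4-(methoxymethoxy)phenyl]-8-(3-methylbut-2-en-1-yl)-3-[(triisopropylsilyl)oxy]-4H-chromen-4-one
Product: 12 3-hydroxy-7-methoxy-5-(methoxymethoxy)-2-[4-(methoxymethoxy)phenyl]-8-(3-methylbut-2-en-1-yl)-4H-chromen-4-one
Conditions: n-Bu4NF, AcOH, THF, 0 °C
Reagents that add atoms: none
Why: Fluoride cleavage of the enol silyl ether, driven by the Si–F bond; the acetic acid buffer keeps the flavonol from standing as its air-sensitive anion, and acetals and the alkene are inert.

Step 9
Reactants: 12 3-hydroxy-7-methoxy-5-(methoxymethoxy)-2-[4-(methoxymethoxy)phenyl]-8-(3-methylbut-2-en-1-yl)-4H-chromen-4-one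
Product: 13 isoanhydroicaritin, 3,5-dihydroxy-2-(4-hydroxyphenyl)-7-methoxy-8-(3-methylbut-2-en-1-yl)-4H-chromen-4-one
Conditions: 3 M aq. HCl, MeOH, 45 °C
Reagents that add atoms: none
Why: Acid-catalysed acetal exchange removes both methoxymethyl groups; the prenyl group has no free hydroxyl on either flanking carbon, so chroman formation is impossible, and dilute acid at mild temperature should not add methanol to the alkene.

## Compound list

1 | 2,6-dihydroxy-4-methoxybenzaldehyde | COc1cc(O)c(C=O)c(O)c1 | starting material
2 | 2-hydroxy-4-methoxy-6-(methoxymethoxy)benzaldehyde | COCOc1cc(OC)cc(O)c1C=O | intermediate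
3 | 4-methoxy-2-(methoxymethoxy)-6-(prop-2-en-1-yloxy)benzaldehyde | COCOc1cc(OC)cc(OCC=C)c1C=O | intermediate
4 | 2-hydroxy-4-methoxy-6-(methoxymethoxy)-3-(prop-2-en-1-yl)benzaldehyde | COCOc1cc(OC)c(CC=C)c(O)c1C=O | intermediate
5 | 2-hydroxy-4-methoxy-6-(methoxymethoxy)-3-(3-methylbut-2-en-1-yl)benzaldehyde | COCOc1cc(OC)c(CC=C(C)C)c(O)c1C=O | intermediate
6 | methyl 4-hydroxybenzoate | COC(=O)c1ccc(O)cc1 | starting material
7 | methyl 4-(methoxymethoxy)benzoate | COCOc1ccc(cc1)C(=O)OC | intermediate
8 | lithium 2,2-dibromo-1-[4-(methoxymethoxy)phenyl]ethen-1-olate | [Li+].[O-]C(=C(Br)Br)c1ccc(OCOC)cc1 | intermediate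
9 | lithium 2-[4-(methoxymethoxy)phenyl]ethyn-1-olate | [Li+].[O-]C#Cc1ccc(OCOC)cc1 | intermediate
10 | triisopropyl({[4-(methoxymethoxy)phenyl]ethynyl}oxy)silane | COCOc1ccc(cc1)C#CO[Si](C(C)C)(C(C)C)C(C)C | intermediate
11 | 7-methoxy-5-(methoxymethoxy)-2-[4-(methoxymethoxy)phenyl]-8-(3-methylbut-2-en-1-yl)-3-[(triisopropylsilyl)oxy]-4H-chromen-4-one | COCOc1ccc(cc1)-c1oc2c(CC=C(C)C)c(OC)cc(OCOC)c2c(=O)c1O[Si](C(C)C)(C(C)C)C(C)C | intermediate
12 | 3-hydroxy-7-methoxy-5-(methoxymethoxy)-2-[4-(methoxymethoxy)phenyl]-8-(3-methylbut-2-en-1-yl)-4H-chromen-4-one | COCOc1ccc(cc1)-c1oc2c(CC=C(C)C)c(OC)cc(OCOC)c2c(=O)c1O | intermediate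
13 | isoanhydroicaritin, 3,5-dihydroxy-2-(4-hydroxyphenyl)-7-methoxy-8-(3-methylbut-2-en-1-yl)-4H-chromen-4-one | COc1cc(O)c2c(=O)c(O)c(-c3ccc(O)cc3)oc2c1CC=C(C)C | target

## Step count and risks

Total: 9 steps. Longest linear sequence: 7 steps (steps 1, 2, 3, 4, 7, 8, 9); the alkyne branch takes 2 steps (5 and 6).

**Step 7 (key step, the one labelled as a proposed new method).** Several things may go wrong:
- The siloxyalkyne may be protonated by the pivalic acid released in the metalation, or activated by cationic trivalent rhodium toward attack by the phenoxide, and so be consumed before insertion.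
- Insertion may occur with the opposite orientation.
- The electron-rich phenoxide or the ynol ether may be oxidised directly at the anode if rhodium turnover lags behind the current.
- The acyl rhodium may decarbonylate.

The fallback uses known chemistry, sets out from 5 and 7 and returns at 12. Ester 7 is converted in one pot (i-Bu2AlH, CH2Cl2, −78 °C; then MeOH, K2CO3 and dimethyl (1-diazo-2-oxopropyl)phosphonate, Ohira–Bestmann homologation) via 4-(methoxymethoxy)benzaldehyde F1 into 1-ethynyl-4-(methoxymethoxy)benzene F2. The lithium acetylide of F2 (n-BuLi, THF, −78 °C, the acetylide used in excess to allow for the phenol) is added to 5 to give racemic 2-{1-hydroxy-3-[4-(methoxymethoxy)phenyl]prop-2-yn-1-yl}-5-methoxy-3-(methoxymethoxy)-6-(3-methylbut-2-en-1-yl)phenol F3. MnO2 in CH2Cl2 oxidises it to 1-[2-hydroxy-4-methoxy-6-(methoxymethoxy)-3-(3-methylbut-2-en-1-yl)phenyl]-3-[4-(methoxymethoxy)phenyl]prop-2-yn-1-one F4. Et2NH in EtOH closes the pyranone in the 6-endo sense to 7-methoxy-5-(methoxymethoxy)-2-[4-(methoxymethoxy)phenyl]-8-(3-methylbut-2-en-1-yl)-4H-chromen-4-one F5, the same structure as A7. C3 lithiation of F5 with LiN(i-Pr)2 at −78 °C, trapping with B(OMe)3 and oxidation of the borate with H2O2/AcOH gives 12. The borate oxidation uses a nucleophilic peroxide and should spare the prenyl alkene, but the sequence costs four more operations.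

**Step 6.** Excess n-BuLi may lithiate the ring ortho to the acetal, the aryl shift may be incomplete, or silylation may occur on carbon to give a silylketene. The fallback sets out from 7 and returns at 9, which is then silylated to 10. The same one-pot reduction and Ohira–Bestmann homologation of 7 gives, via 4-(methoxymethoxy)benzaldehyde F6, 1-ethynyl-4-(methoxymethoxy)benzene F7. Its lithium acetylide (LiN(SiMe3)2, THF, −78 °C) is oxidised with t-BuOOLi (from t-BuOOH and LiN(SiMe3)2) to the same ynolate 9, which is silylated with TIPSOTf to 10. No alkyllithium is then present beside the acetal.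

**Step 3.** Prolonged heating may cause thermal loss of the acetal, loss of the formyl group after migration to the substituted ortho carbon, or decomposition of the aldehyde. The fallback sets out from 1 and returns at 5. Direct C-prenylation of 1 with prenyl bromide and aqueous KOH at 0 °C gives 2,6-dihydroxy-4-methoxy-3-(3-methylbut-2-en-1-yl)benzaldehyde F8. One equivalent of MOMCl with i-Pr2NEt should then etherify the hydroxyl flanked by hydrogen in preference to the one buttressed by the prenyl group, giving 5. This is shorter, but C- versus O-alkylation and the site of protection depend on modest preferences.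

**Step 4.** The double bond may migrate into conjugation with the ring through ruthenium hydride species, the exchange may stop at the 2-butenyl stage, or the chelating salicylaldehyde may slow the catalyst. The fallback sets out from 1 and returns at 5. Mono-O-prenylation of 1 (prenyl bromide, K2CO3, acetone) gives 2-hydroxy-4-methoxy-6-[(3-methylbut-2-en-1-yl)oxy]benzaldehyde F9. A para-Claisen–Cope rearrangement (Eu(fod)3, CHCl3, 60 °C, or PhNEt2 with heating) carries the intact prenyl group through the ortho dienone to the para carbon, giving 2,6-dihydroxy-4-methoxy-3-(3-methylbut-2-en-1-yl)benzaldehyde F10. Selective acetal formation on the less hindered hydroxyl, as above, gives 5.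

## Further compounds

F1 | step 7 | 4-(methoxymethoxy)benzaldehyde | COCOc1ccc(C=O)cc1
F2 | step 7 | 1-ethynyl-4-(methoxymethoxy)benzene | COCOc1ccc(cc1)C#C
F3 | step 7 | 2-{1-hydroxy-3-[4-(methoxymethoxy)phenyl]prop-2-yn-1-yl}-5-methoxy-3-(methoxymethoxy)-6-(3-methylbut-2-en-1-yl)phenol (racemic) | COCOc1cc(OC)c(CC=C(C)C)c(O)c1C(O)C#Cc1ccc(OCOC)cc1
F4 | step 7 | 1-[2-hydroxy-4-methoxy-6-(methoxymethoxy)-3-(3-methylbut-2-en-1-yl)phenyl]-3-[4-(methoxymethoxy)phenyl]prop-2-yn-1-one | COCOc1cc(OC)c(CC=C(C)C)c(O)c1C(=O)C#Cc1ccc(OCOC)cc1
F5 | step 7 | 7-methoxy-5-(methoxymethoxy)-2-[4-(methoxymethoxy)phenyl]-8-(3-methylbut-2-en-1-yl)-4H-chromen-4-one | COCOc1ccc(cc1)-c1cc(=O)c2c(OCOC)cc(OC)c(CC=C(C)C)c2o1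
F6 | step 6 | 4-(methoxymethoxy)benzaldehyde | COCOc1ccc(C=O)cc1
F7 | step 6 | 1-ethynyl-4-(methoxymethoxy)benzene | COCOc1ccc(cc1)C#C
F8 | step 3 | 2,6-dihydroxy-4-methoxy-3-(3-methylbut-2-en-1-yl)benzaldehyde | COc1cc(O)c(C=O)c(O)c1CC=C(C)C
F9 | step 4 | 2-hydroxy-4-methoxy-6-[(3-methylbut-2-en-1-yl)oxy]benzaldehyde | COc1cc(O)c(C=O)c(OCC=C(C)C)c1
F10 | step 4 | 2,6-dihydroxy-4-methoxy-3-(3-methylbut-2-en-1-yl)benzaldehyde | COc1cc(O)c(C=O)c(O)c1CC=C(C)C
A1 | alternative 1 | 1-[2-hydroxy-4,6-dimethoxy-3-(3-methylbut-2-en-1-yl)phenyl]ethan-1-one | CC(=O)c1c(O)c(CC=C(C)C)c(OC)cc1OC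
A2 | alternative 1 | {[1,3-dimethoxy-2-(3-methylbut-2-en-1-yl)buta-1,3-dien-1-yl]oxy}trimethylsilane | COC(=C)C(CC=C(C)C)=C(OC)O[Si](C)(C)C
A3 | alternative 1 | 4,4-dimethoxybut-3-en-2-one | CC(=O)C=C(OC)OC
A4 | alternative 2 | 5-ethoxy-3-methoxy-2-(3-methylbut-2-en-1-yl)phenol | CCOc1cc(O)c(CC=C(C)C)c(OC)c1
A5 | alternative 2 | 3-ethoxycyclobut-2-en-1-one | CCOC1=CC(=O)C1
A6 | alternative 2 | 1-methoxy-5-methylhex-4-en-1-yne | COC#CCC=C(C)C
A7 | alternative 3 | 7-methoxy-5-(methoxymethoxy)-2-[4-(methoxymethoxy)phenyl]-8-(3-methylbut-2-en-1-yl)-4H-chromen-4-one | COCOc1ccc(cc1)-c1cc(=O)c2c(OCOC)cc(OC)c(CC=C(C)C)c2o1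
A8 | alternative 3 | 2-iodo-5-methoxy-3-(methoxymethoxy)-6-(3-methylbut-2-en-1-yl)phenol | COCOc1cc(OC)c(CC=C(C)C)c(O)c1I
A9 | alternative 3 | 1-ethynyl-4-(methoxymethoxy)benzene | COCOc1ccc(cc1)C#C
A10 | alternative 3 | carbon monoxide | [C-]#[O+]
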